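## Retrosynthetic overview

1. The caffeoyl C=C bond is cut by Horner–Wadsworth–Emmons olefination: a phosphonoacetate on the C3 CH2O arm plus bis-silylated 3,4-dihydroxybenzaldehyde; the four aryl silyl ethers fall last.
2. The C4 benzyl centre comes from hydrogenation of a C4 benzylidene oxolane on the face away from the C3 arm (3,4-cis).
3. The oxolane, the only ring that is built (the benzene rings come in with the starting materials), is closed in step 4 from three pieces: an erythro 1-aryl-2,3-epoxypropan-1-ol, vinyltriphenylphosphonium bromide and silylated vanillin. O1–C5 forms by oxa-Michael addition, C3–C4 by attack of the resulting ylide on the epoxide, then a Wittig reaction at C4.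
4. Enabling feature: the ring unit O1–C2(aryl)–C3 with a CH2O branch on C3. O1 can be an alkoxide and C3/CH2O an epoxide, so the unit is a nucleophile (O1)/electrophile (C3) pair that matches C5=C4 of a vinylphosphonium salt (C5 electrophile, C4 ylide nucleophile); the epoxide oxygen ends as the ester oxygen.
5. The epoxy alcohol comes from Sharpless kinetic resolution of the vinyl carbinol made from silylated vanillin and vinylmagnesium bromide.

Key step: step 4

Assumption: the benzylidene intermediate is drawn as the Z isomer expected from the less crowded Wittig transition state; the E isomer would serve equally, because this alkene is reduced in step 6.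

## Route

Step 1
Reactants: 1 vanillin
Product: 2 3-methoxy-4-[(triisopropylsilyl)oxy]benzaldehyde
Conditions: i-Pr3SiCl (1.1 equiv), imidazole (2.2 equiv), DMF, 0 °C → rt
Reagents that add atoms: triisopropylsilyl chloride, CC(C)[Si](Cl)(C(C)C)C(C)C
Why: Imidazole-promoted silyl ether formation at the phenol should be clean because the aldehyde is inert to the silyl chloride, and the bulky triisopropylsilyl ether is chosen to survive the alkoxide, ylide and hydrogenation steps.

Step 2
Reactants: 2 3-methoxy-4-[(triisopropylsilyl)oxy]benzaldehyde; 3 vinylmagnesium bromide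
Product: 4 rac-1-{3-methoxy-4-[(triisopropylsilyl)oxy]phenyl}prop-2-en-1-ol
Conditions: THF, −78 → 0 °C; then aq. NH4Cl
Reagents that add atoms: none
Why: Grignard 1,2-addition of the vinyl nucleophile to the aldehyde should give the racemic secondary allylic alcohol, whose carbinol centre is resolved in step 3.

Step 3
Reactants: 4 rac-1-{3-methoxy-4-[(triisopropylsilyl)oxy]phenyl}prop-2-en-1-ol
Product: 5 (S)-{3-methoxy-4-[(triisopropylsilyl)oxy]phenyl}[(2R)-oxiran-2-yl]methanol
Conditions: Ti(OiPr)4 (0.15 equiv), L-(+)-DIPT (0.18 equiv), t-BuOOH (0.55 equiv, isooctane), 4 Å molecular sieves, CH2Cl2, −20 °C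
Reagents that add atoms: tert-butyl hydroperoxide, CC(C)(C)OO
Why: Sharpless kinetic resolution (titanium tartrate asymmetric epoxidation): with L-(+)-DIPT the (R)-alcohol should be epoxidised much faster than its enantiomer and on the alkene face anti to the aryl group, which sets the (S)-carbinol and (R)-oxirane centres of the erythro epoxy alcohol in one operation, while the slow (S)-alcohol stays behind and is separated.

Step 4
Reactants: 5 (S)-{3-methoxy-4-[(triisopropylsilyl)oxy]phenyl}[(2R)-oxiran-2-yl]methanol; 6 triphenyl(vinyl)phosphonium bromide; 2 3-methoxy-4-[(triisopropylsilyl)oxy]benzaldehyde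
Product: 10 {(2R,3S,4Z)-4-{3-methoxy-4-[(triisopropylsilyl)oxy]benzylidene}-2-{3-methoxy-4-[(triisopropylsilyl)oxy]phenyl}oxolan-3-yl}methanol, via β-alkoxy ylide 7 (not isolated), via betaine 8 (not isolated), via γ-oxido ylide 9 (not isolated)
Conditions: NaN(SiMe3)2 (1.05 equiv), THF, −20 °C; 6 (1.1 equiv), −20 → 40 °C; NaN(SiMe3)2 (1.1 equiv), −78 °C; 2 (1.2 equiv), −78 °C → rt; then H2O
Reagents that add atoms: none
Why: Proposed new method: the sodium alkoxide of 5 adds to the CH2 terminus of the vinylphosphonium salt 6 (oxa-Michael addition, O1–C5 bond) to give ylide 7, whose carbanionic carbon opens the tethered epoxide at its internal carbon in an SN2 step (C3–C4 bond) to give betaine 8, and a second equivalent of base turns 8 into the γ-oxido ylide 9, which olefinates aldehyde 2 in a Wittig reaction. The closest known reaction types are the Schweizer annulation, in which an alkoxide adds to a vinylphosphonium salt and the ylide is trapped inside the molecule, and the alkylation of phosphonium ylides by epoxides followed by Wittig reaction of the γ-oxido ylide; what is new is that the epoxide is the internal trap of the conjugate-addition ylide. The oxolane closes in the 5-exo-tet mode, with the breaking epoxide C–O bond outside the forming ring. The C3 stereocentre is set by inversion at the (R)-configured epoxide carbon and so comes out trans to the C2 aryl group fixed in step 3, while the phosphonium-bearing C4 centre is transient and becomes sp2. The step needs attack at the internal and not the terminal epoxide carbon, which the three-atom tether secures (5-exo over 6-endo), and oxa-Michael addition faster than Payne rearrangement of the epoxy alkoxide, which the high electrophilicity of 6 at low temperature secures. The alkene geometry is of no consequence because step 6 reduces this bond.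

Step 5
Reactants: 10 {(2R,3S,4Z)-4-{3-methoxy-4-[(triisopropylsilyl)oxy]benzylidene}-2-{3-methoxy-4-[(triisopropylsilyl)oxy]phenyl}oxolan-3-yl}methanol; 11 (diethoxyphosphoryl)acetic acid
Product: 12 {(2R,3S,4Z)-4-{3-methoxy-4-[(triisopropylsilyl)oxy]benzylidene}-2-{3-methoxy-4-[(triisopropylsilyl)oxy]phenyl}oxolan-3-yl}methyl (diethoxyphosphoryl)acetate
Conditions: 11 (1.3 equiv), EDC·HCl (1.5 equiv), DMAP (0.1 equiv), CH2Cl2, 0 °C → rt
Reagents that add atoms: none
Why: Steglich-type carbodiimide esterification of the only free hydroxyl group should be straightforward, and the acyl group both keeps the alcohol from steering the hydrogenation and carries the phosphonate needed in step 8.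

Step 6
Reactants: 12 {(2R,3S,4Z)-4-{3-methoxy-4-[(triisopropylsilyl)oxy]benzylidene}-2-{3-methoxy-4-[(triisopropylsilyl)oxy]phenyl}oxolan-3-yl}methyl (diethoxyphosphoryl)acetate
Product: 13 {(2R,3S,4S)-4-{3-methoxy-4-[(triisopropylsilyl)oxy]benzyl}-2-{3-methoxy-4-[(triisopropylsilyl)oxy]phenyl}oxolan-3-yl}methyl (diethoxyphosphoryl)acetate
Conditions: H2 (1 atm), 5% Rh/Al2O3, EtOAc, rt
Reagents that add atoms: none
Why: Heterogeneous catalytic hydrogenation should deliver hydrogen to the exocyclic alkene from the ring face opposite to the adjacent C3 acyloxymethyl arm, which places the new C4 benzyl group cis to that arm (4S), and rhodium on alumina is chosen because it is little prone to hydrogenolysis of allylic and benzylic C–O bonds.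

Step 7
Reactants: 14 3,4-dihydroxybenzaldehyde
Product: 15 3,4-bis[(tert-butyldimethylsilyl)oxy]benzaldehyde
Conditions: t-BuMe2SiCl (2.4 equiv), imidazole (5 equiv), DMF, rt
Reagents that add atoms: tert-butyldimethylsilyl chloride, CC(C)(C)[Si](C)(C)Cl
Why: Imidazole-promoted silyl ether formation should cap both catechol hydroxyl groups so that the aldehyde can enter the base-mediated olefination.

Step 8
Reactants: 13 {(2R,3S,4S)-4-{3-methoxy-4-[(triisopropylsilyl)oxy]benzyl}-2-{3-methoxy-4-[(triisopropylsilyl)oxy]phenyl}oxolan-3-yl}methyl (diethoxyphosphoryl)acetate; 15 3,4-bis[(tert-butyldimethylsilyl)oxy]benzaldehyde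
Product: 16 {(2R,3S,4S)-4-{3-methoxy-4-[(triisopropylsilyl)oxy]benzyl}-2-{3-methoxy-4-[(triisopropylsilyl)oxy]phenyl}oxolan-3-yl}methyl (E)-3-{3,4-bis[(tert-butyldimethylsilyl)oxy]phenyl}prop-2-enoate
Conditions: NaN(SiMe3)2 (1.05 equiv), THF, −78 °C; 15 (1.2 equiv), −78 → 0 °C
Reagents that add atoms: none
Why: Horner–Wadsworth–Emmons olefination of the stabilised phosphonoacetate anion with an aryl aldehyde should give the (E)-cinnamate selectively, without touching the three ring stereocentres.

Step 9
Reactants: 16 {(2R,3S,4S)-4-{3-methoxy-4-[(triisopropylsilyl)oxy]benzyl}-2-{3-methoxy-4-[(triisopropylsilyl)oxy]phenyl}oxolan-3-yl}methyl (E)-3-{3,4-bis[(tert-butyldimethylsilyl)oxy]phenyl}prop-2-enoate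
Product: 17 [(2R,3S,4S)-4-(4-hydroxy-3-methoxybenzyl)-2-(4-hydroxy-3-methoxyphenyl)oxolan-3-yl]methyl (E)-3-(3,4-dihydroxyphenyl)prop-2-enoate
Conditions: Bu4NF (4.4 equiv), AcOH (4.4 equiv), THF, 0 °C
Reagents that add atoms: none
Why: Fluoride-mediated cleavage of the four aryl silyl ethers, buffered with acetic acid, should free the phenols without harming the cinnamate ester, the catechol or the acid-sensitive benzylic ether at C2.

## Compound list

1 | vanillin (4-hydroxy-3-methoxybenzaldehyde) | COc1cc(C=O)ccc1O | starting material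
2 | 3-methoxy-4-[(triisopropylsilyl)oxy]benzaldehyde | COc1cc(C=O)ccc1O[Si](C(C)C)(C(C)C)C(C)C | intermediate
3 | vinylmagnesium bromide | C=C[Mg]Br | starting material
4 | rac-1-{3-methoxy-4-[(triisopropylsilyl)oxy]phenyl}prop-2-en-1-ol | COc1cc(C(O)C=C)ccc1O[Si](C(C)C)(C(C)C)C(C)C | intermediate
5 | (S)-{3-methoxy-4-[(triisopropylsilyl)oxy]phenyl}[(2R)-oxiran-2-yl]methanol (erythro epoxy alcohol) | COc1cc([C@H](O)[C@H]2CO2)ccc1O[Si](C(C)C)(C(C)C)C(C)C | intermediate
6 | triphenyl(vinyl)phosphonium bromide | C=C[P+](c1ccccc1)(c1ccccc1)c1ccccc1.[Br-] | starting material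
7 | β-alkoxy ylide: triphenyl(2-{(S)-{3-methoxy-4-[(triisopropylsilyl)oxy]phenyl}[(2R)-oxiran-2-yl]methoxy}ethylidene)phosphorane | COc1cc([C@H](OCC=P(c2ccccc2)(c2ccccc2)c2ccccc2)[C@H]2CO2)ccc1O[Si](C(C)C)(C(C)C)C(C)C | intermediate (not isolated)
8 | betaine: [(2R,3S)-2-{3-methoxy-4-[(triisopropylsilyl)oxy]phenyl}-4-(triphenylphosphonio)oxolan-3-yl]methanolate (C4 configuration not defined, lost in the next event) | [O-]C[C@H]1[C@H](c2ccc(O[Si](C(C)C)(C(C)C)C(C)C)c(OC)c2)OCC1[P+](c1ccccc1)(c1ccccc1)c1ccccc1 | intermediate (not isolated)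
9 | γ-oxido ylide: sodium [(2R,3S)-2-{3-methoxy-4-[(triisopropylsilyl)oxy]phenyl}-4-(triphenylphosphoranylidene)oxolan-3-yl]methanolate | [Na+].[O-]C[C@H]1[C@H](c2ccc(O[Si](C(C)C)(C(C)C)C(C)C)c(OC)c2)OCC1=P(c1ccccc1)(c1ccccc1)c1ccccc1 | intermediate (not isolated)
10 | {(2R,3S,4Z)-4-{3-methoxy-4-[(triisopropylsilyl)oxy]benzylidene}-2-{3-methoxy-4-[(triisopropylsilyl)oxy]phenyl}oxolan-3-yl}methanol | OC[C@H]1[C@H](c2ccc(O[Si](C(C)C)(C(C)C)C(C)C)c(OC)c2)OC/C1=C\c1ccc(O[Si](C(C)C)(C(C)C)C(C)C)c(OC)c1 | intermediate
11 | (diethoxyphosphoryl)acetic acid | CCOP(=O)(OCC)CC(=O)O | starting material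
12 | {(2R,3S,4Z)-4-{3-methoxy-4-[(triisopropylsilyl)oxy]benzylidene}-2-{3-methoxy-4-[(triisopropylsilyl)oxy]phenyl}oxolan-3-yl}methyl (diethoxyphosphoryl)acetate | CCOP(=O)(OCC)CC(=O)OC[C@H]1[C@H](c2ccc(O[Si](C(C)C)(C(C)C)C(C)C)c(OC)c2)OC/C1=C\c1ccc(O[Si](C(C)C)(C(C)C)C(C)C)c(OC)c1 | intermediate
13 | {(2R,3S,4S)-4-{3-methoxy-4-[(triisopropylsilyl)oxy]benzyl}-2-{3-methoxy-4-[(triisopropylsilyl)oxy]phenyl}oxolan-3-yl}methyl (diethoxyphosphoryl)acetate | CCOP(=O)(OCC)CC(=O)OC[C@H]1[C@H](c2ccc(O[Si](C(C)C)(C(C)C)C(C)C)c(OC)c2)OC[C@H]1Cc1ccc(O[Si](C(C)C)(C(C)C)C(C)C)c(OC)c1 | intermediate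
14 | 3,4-dihydroxybenzaldehyde | O=Cc1ccc(O)c(O)c1 | starting material
15 | 3,4-bis[(tert-butyldimethylsilyl)oxy]benzaldehyde | O=Cc1ccc(O[Si](C)(C)C(C)(C)C)c(O[Si](C)(C)C(C)(C)C)c1 | intermediate
16 | {(2R,3S,4S)-4-{3-methoxy-4-[(triisopropylsilyl)oxy]benzyl}-2-{3-methoxy-4-[(triisopropylsilyl)oxy]phenyl}oxolan-3-yl}methyl (E)-3-{3,4-bis[(tert-butyldimethylsilyl)oxy]phenyl}prop-2-enoate | CC(C)(C)[Si](C)(C)Oc1ccc(/C=C/C(=O)OC[C@H]2[C@H](c3ccc(O[Si](C(C)C)(C(C)C)C(C)C)c(OC)c3)OC[C@H]2Cc2ccc(O[Si](C(C)C)(C(C)C)C(C)C)c(OC)c2)cc1O[Si](C)(C)C(C)(C)C | intermediate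
17 | [(2R,3S,4S)-4-(4-hydroxy-3-methoxybenzyl)-2-(4-hydroxy-3-methoxyphenyl)oxolan-3-yl]methyl (E)-3-(3,4-dihydroxyphenyl)prop-2-enoate | COc1cc(C[C@@H]2CO[C@@H](c3ccc(O)c(OC)c3)[C@@H]2COC(=O)/C=C/c2ccc(O)c(O)c2)ccc1O | target

## Step count and risks

Total step count: 9. Longest linear sequence: 8 steps (steps 1, 2, 3, 4, 5, 6, 8 and 9, from vanillin); step 7 is a one-step side branch.

Steps most likely to fail:

**Step 4 (proposed new method).** Payne rearrangement of the epoxy alkoxide may outrun the conjugate addition, the ylide may open the epoxide at the terminal carbon (6-endo), or the C4 ylide may reversibly expel the ring oxygen before the Wittig reaction. The fallback uses known chemistry and sets out from 5, together with 4 (racemic, or the enantiomer left over from step 3). PBr3 in ether at 0 °C should convert 4, with allylic transposition, into (E)-1-(3-bromoprop-1-enyl)-3-methoxy-4-[(triisopropylsilyl)oxy]benzene F1. Williamson etherification of 5 with F1 (NaH, THF, 0 °C) should give the epoxy cinnamyl ether F2. Cp2TiCl (trivalent titanium, made in the flask from Cp2TiCl2 and zinc dust, THF, rt) should open the epoxide homolytically to the secondary C3 radical. This radical closes 5-exo-trig onto the cinnamyl alkene through a chair-like transition state (2,3-trans, 3,4-cis) and, after reduction of the benzylic radical and protonation, gives the bis-silylated oxolane alcohol F3. Esterification of F3 with 11 under the conditions of step 5 returns to the route at 13, so that steps 4 to 6 are bypassed.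

**Step 6.** Hydrogen may be delivered to the wrong face, the allylic C5–O1 or the benzylic C2–O1 bond may be hydrogenolysed, the double bond may migrate into the ring, or an arene may be partly saturated. The fallback sets out from 12 and comes back at 13 without a new compound: radical hydrogenation by hydrogen-atom transfer (Mn(dpm)3 cat., PhSiH3, t-BuOOH, i-PrOH, rt). A metal hydride hands a hydrogen atom to C4 from the less hindered face and the benzylic radical is then quenched; no metal surface is involved, so C–O hydrogenolysis and steering by polar groups are excluded.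

**Step 3.** The electron-rich benzylic alcohol may ionise, the terminal epoxide may be opened by isopropoxide at the Lewis-acidic titanium centre, or the rate difference between the enantiomers may be too small. The fallback sets out from 4 and comes back at 5. Lipase-catalysed acylation (immobilised Candida antarctica lipase B, vinyl acetate, hexane, rt) should acylate the (R)-alcohol selectively to (R)-1-{3-methoxy-4-[(triisopropylsilyl)oxy]phenyl}prop-2-enyl acetate F4. After separation from the (S)-alcohol, i-Bu2AlH (CH2Cl2, −78 °C) should free (R)-1-{3-methoxy-4-[(triisopropylsilyl)oxy]phenyl}prop-2-en-1-ol F5. Hydroxyl-directed epoxidation with VO(acac)2 (cat.) and t-BuOOH (CH2Cl2, 0 °C) should then give 5, the erythro isomer being favoured for a vinyl carbinol and the threo isomer removed by chromatography.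

## Further compounds

F1 | step 4 | (E)-1-(3-bromoprop-1-enyl)-3-methoxy-4-[(triisopropylsilyl)oxy]benzene | BrC/C=C/c1ccc(O[Si](C(C)C)(C(C)C)C(C)C)c(OC)c1
F2 | step 4 | (2R)-2-{(S)-{3-methoxy-4-[(triisopropylsilyl)oxy]phenyl}{[(E)-3-{3-methoxy-4-[(triisopropylsilyl)oxy]phenyl}prop-2-enyl]oxy}methyl}oxirane | COc1cc([C@H](OC/C=C/c2ccc(O[Si](C(C)C)(C(C)C)C(C)C)c(OC)c2)[C@H]2CO2)ccc1O[Si](C(C)C)(C(C)C)C(C)C
F3 | step 4 | {(2R,3S,4S)-4-{3-methoxy-4-[(triisopropylsilyl)oxy]benzyl}-2-{3-methoxy-4-[(triisopropylsilyl)oxy]phenyl}oxolan-3-yl}methanol | OC[C@H]1[C@H](c2ccc(O[Si](C(C)C)(C(C)C)C(C)C)c(OC)c2)OC[C@H]1Cc1ccc(O[Si](C(C)C)(C(C)C)C(C)C)c(OC)c1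
F0 | step 6 | none | none
F4 | step 3 | (R)-1-{3-methoxy-4-[(triisopropylsilyl)oxy]phenyl}prop-2-enyl acetate | COc1cc([C@H](OC(C)=O)C=C)ccc1O[Si](C(C)C)(C(C)C)C(C)C
F5 | step 3 | (R)-1-{3-methoxy-4-[(triisopropylsilyl)oxy]phenyl}prop-2-en-1-ol | COc1cc([C@H](O)C=C)ccc1O[Si](C(C)C)(C(C)C)C(C)C
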